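The route rests on removing the C4 methylene from the dihydropyran ring. C4 is a lone CH2 flanked by arene carbon C4a and carbinol carbon C3, so the chroman maps onto a benzofuran-3-one lacking one carbon in its aryl–carbonyl bond. Insertion of the diazo carbon of (trimethylsilyl)diazomethane into that bond, with a 1,2-shift of the aryl carbon, enlarges the furanone to the chroman-3-one in a single operation and creates C3–C4 and C4–C4a. The precursor is the (2R)-2-allyl-2-methylbenzofuran-3-one 5-methyl ester, whose quaternary C2 is installed earlier by palladium-catalysed decarboxylative asymmetric allylation; reduction, acetylation and cross-metathesis finish the target.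

Key step: step 6

Assumption: the target is (2R,3R), with the C3 acetoxy group cis to the C2 side chain; the sense of induction in step 5 is assumed to parallel that of 2-methyl-1-tetralone-type enol carbonates, which calls for the (R)-ligand, and the antipodal ligand would be used if a first run showed the opposite sense.

Step 1
Reactants: 1 methyl 4-hydroxybenzoate; 2 propanoyl chloride
Product: 3 methyl 4-(propanoyloxy)benzoate
Conditions: Et3N, DMAP (cat.), CH2Cl2, 0 °C → rt
Reagents that add atoms: none
Why: DMAP-assisted O-acylation of the phenol by the acid chloride should be clean, because the phenolic oxygen is the only nucleophile and the methyl ester is inert.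

Step 2
Reactants: 3 methyl 4-(propanoyloxy)benzoate
Product: 4 methyl 4-hydroxy-3-propanoylbenzoate
Conditions: AlCl3 (3 equiv), neat, 140–150 °C; then ice, 2 M HCl
Reagents that add atoms: none
Why: Fries rearrangement, in which the acylium ion released by AlCl3 can return only ortho to the oxygen because the para position carries the ester, and the chelated ortho-hydroxy ketone is the thermodynamic sink.

Step 3
Reactants: 4 methyl 4-hydroxy-3-propanoylbenzoate
Product: 6 methyl 2-methyl-3-oxo-2,3-dihydrobenzofuran-5-carboxylate (racemic), via α-bromoketone 5 (not isolated)
Conditions: CuBr2 (2.1 equiv), EtOAc/CHCl3, reflux; filter, evaporate; NaOAc, degassed MeOH, 50 °C, Ar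
Reagents that add atoms: none
Why: CuBr2 brominates the enolisable α-carbon of the ketone in preference to the doubly deactivated ring, and the phenol oxygen then displaces the secondary bromide in a 5-exo-tet Williamson closure; C2 is left racemic on purpose because it is flattened in the next step.

Step 4
Reactants: 6 methyl 2-methyl-3-oxo-2,3-dihydrobenzofuran-5-carboxylate; 7 allyl chloroformate
Product: 8 methyl 3-{[(allyloxy)carbonyl]oxy}-2-methylbenzofuran-5-carboxylate
Conditions: iPr2NEt, DMAP (10 mol%), CH2Cl2, 0 °C → rt, Ar
Reagents that add atoms: none
Why: The ketone equilibrates with its aromatic 3-hydroxybenzofuran enol, whose oxygen should be acylated by the hard chloroformate under amine/DMAP catalysis to give the enol carbonate (enol O-acylation).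

Step 5
Reactants: 8 methyl 3-{[(allyloxy)carbonyl]oxy}-2-methylbenzofuran-5-carboxylate
Product: 9 methyl (2R)-2-allyl-2-methyl-3-oxo-2,3-dihydrobenzofuran-5-carboxylate
Conditions: Pd2(dba)3 (2.5 mol%), (R)-t-Bu-PHOX (6.25 mol%), THF, 25 °C
Reagents that add atoms: none
Why: Decarboxylative asymmetric allylic alkylation (Tsuji–Trost type), in which zerovalent palladium ionises the allyl carbonate, CO2 is lost and the π-allylpalladium benzofuran-3-olate pair recombines at C2, the chiral P,N-ligand choosing the enolate face so that (2R) should result.

Step 6
Reactants: 9 methyl (2R)-2-allyl-2-methyl-3-oxo-2,3-dihydrobenzofuran-5-carboxylate; 10 (trimethylsilyl)diazomethane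
Product: 12 methyl (2R)-2-allyl-2-methyl-3-oxochroman-6-carboxylate, via C4-silyl ketone 11 (not isolated)
Conditions: BF3·OEt2 (1.5 equiv), 10 (2 M in hexanes, 2 equiv), CH2Cl2, −78 → 0 °C; sat. aq. NaHCO3; then 1 M HCl, THF, rt
Reagents that add atoms: none
Why: BF3 activates the C3 carbonyl of 9, the nucleophilic diazo carbon of 10 adds to C3, and in the resulting diazonium betaine the aryl carbon (the future C4a) shifts to the diazo-derived carbon as N2 departs, which forms C3–C4 and C4–C4a and leaves the C4-silyl ketone 11. The closest known reaction type is the Lewis acid-promoted diazoalkane homologation of benzo-fused cyclic aryl ketones with aryl migration (1-indanone to 2-tetralone, a Tiffeneau–Demjanov-type ring enlargement). The dihydropyranone ring is therefore closed by a one-carbon ring expansion through a 1,2-aryl shift and not by an end-to-end cyclisation. No stereocentre is created: C2 is quaternary, carries no hydrogen and is not touched, so (2R) is carried through, and the transient silyl-bearing C4 becomes a CH2 on protodesilylation during the acidic work-up. The step needs aryl rather than C2 migration, which the substrate secures because C2 is fully substituted and bears the electron-withdrawing ring oxygen, whereas the migrating aryl carbon is ortho to the donating ether oxygen. It also needs a single insertion, which the bulky C4 silyl group of 11 secures by shielding the new, more electrophilic ketone until work-up, while the alkene and the ester are inert to the reagent at low temperature.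

Step 7
Reactants: 12 methyl (2R)-2-allyl-2-methyl-3-oxochroman-6-carboxylate
Product: 13 methyl (2R,3R)-2-allyl-3-hydroxy-2-methylchroman-6-carboxylate
Conditions: (S)-Me-CBS oxazaborolidine (20 mol%), catecholborane (1.8 equiv), toluene, −78 → −40 °C; MeOH quench
Reagents that add atoms: none
Why: Corey–Bakshi–Shibata reduction, in which the oxazaborolidine distinguishes the quaternary C2 (large) from the C4 methylene (small) and should deliver hydride to the face that gives the (3R)-alcohol with OH cis to the allyl group, as expected for the (S)-catalyst, while catecholborane leaves the terminal alkene and the ester alone.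

Step 8
Reactants: 13 methyl (2R,3R)-2-allyl-3-hydroxy-2-methylchroman-6-carboxylate
Product: 14 methyl (2R,3R)-3-acetoxy-2-allyl-2-methylchroman-6-carboxylate
Conditions: Ac2O, pyridine, DMAP (cat.), CH2Cl2, rt
Reagents that add atoms: acetic anhydride, CC(=O)OC(C)=O
Why: DMAP-catalysed acyl transfer to the secondary alcohol, which proceeds with retention at C3 because the C–O bond is not broken.

Step 9
Reactants: 14 methyl (2R,3R)-3-acetoxy-2-allyl-2-methylchroman-6-carboxylate; 15 2-methylbut-3-en-2-ol
Product: 16 methyl (2R,3R)-3-acetoxy-2-[(2E)-4-hydroxy-4-methylpent-2-en-1-yl]-2-methylchroman-6-carboxylate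
Conditions: second-generation Grubbs catalyst RuCl2(=CHPh)(PCy3)(SIMes) (5 mol%), 15 (5 equiv), CH2Cl2, 40 °C
Reagents that add atoms: none
Why: Olefin cross-metathesis, in which the terminal alkene of 14 couples with the hindered tertiary allylic alcohol that homodimerises only slowly, and the reversible process should settle on the E-alkene while ethene escapes.

Compound list
1 | methyl 4-hydroxybenzoate | COC(=O)c1ccc(O)cc1 | starting material
2 | propanoyl chloride | CCC(=O)Cl | starting material
3 | methyl 4-(propanoyloxy)benzoate | CCC(=O)Oc1ccc(cc1)C(=O)OC | intermediate
4 | methyl 4-hydroxy-3-propanoylbenzoate | CCC(=O)c1cc(ccc1O)C(=O)OC | intermediate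
5 | methyl 3-(2-bromopropanoyl)-4-hydroxybenzoate (racemic, not isolated) | CC(Br)C(=O)c1cc(ccc1O)C(=O)OC | intermediate
6 | methyl 2-methyl-3-oxo-2,3-dihydrobenzofuran-5-carboxylate (racemic) | COC(=O)c1ccc2c(c1)C(=O)C(C)O2 | intermediate
7 | allyl chloroformate | C=CCOC(=O)Cl | starting material
8 | methyl 3-{[(allyloxy)carbonyl]oxy}-2-methylbenzofuran-5-carboxylate | COC(=O)c1ccc2oc(C)c(OC(=O)OCC=C)c2c1 | intermediate
9 | methyl (2R)-2-allyl-2-methyl-3-oxo-2,3-dihydrobenzofuran-5-carboxylate | COC(=O)c1ccc2c(c1)C(=O)[C@@](C)(CC=C)O2 | intermediate
10 | (trimethylsilyl)diazomethane | C[Si](C)(C)C=[N+]=[N-] | starting material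
11 | methyl (2R)-2-allyl-2-methyl-3-oxo-4-(trimethylsilyl)chroman-6-carboxylate (mixture of C4 epimers, not isolated) | COC(=O)c1ccc2c(c1)C([Si](C)(C)C)C(=O)[C@@](C)(CC=C)O2 | intermediate
12 | methyl (2R)-2-allyl-2-methyl-3-oxochroman-6-carboxylate | COC(=O)c1ccc2c(c1)CC(=O)[C@@](C)(CC=C)O2 | intermediate
13 | methyl (2R,3R)-2-allyl-3-hydroxy-2-methylchroman-6-carboxylate | COC(=O)c1ccc2c(c1)C[C@@H](O)[C@@](C)(CC=C)O2 | intermediate
14 | methyl (2R,3R)-3-acetoxy-2-allyl-2-methylchroman-6-carboxylate | COC(=O)c1ccc2c(c1)C[C@@H](OC(C)=O)[C@@](C)(CC=C)O2 | intermediate
15 | 2-methylbut-3-en-2-ol | CC(C)(O)C=C | starting material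
16 | methyl (2R,3R)-3-acetoxy-2-[(2E)-4-hydroxy-4-methylpent-2-en-1-yl]-2-methylchroman-6-carboxylate | COC(=O)c1ccc2c(c1)C[C@@H](OC(C)=O)[C@@](C)(C/C=C/C(C)(C)O)O2 | target

Total step count: 9. Longest linear sequence: 9 steps (1 to 16); all other partners are commercial.

Steps most likely to fail

Step 6. The carbonyl of 9 is a hindered vinylogous ester, so addition of the diazo carbon may be slow enough for the reagent to decompose under the Lewis acid. The betaine may also collapse to the spiro-epoxide instead of rearranging, or migration of C2 or a second insertion may compete. The fallback sets out from 9 and changes the carbon source and the trigger of the aryl shift. Wittig methylenation with Ph3P=CH2 (from Ph3PCH3Br and KOtBu, toluene, 80 °C) should give methyl (2R)-2-allyl-2-methyl-3-methylidene-2,3-dihydrobenzofuran-5-carboxylate F1. Treating this alkene with PhI(OH)OTs in 95% aqueous methanol at room temperature should then bring about the known oxidative ring expansion of exocyclic aryl alkenes, in which the aryl carbon shifts onto the former methylidene carbon. The electron-rich 1,1-disubstituted aryl alkene is expected to react well before the allyl group, and the route is rejoined at 12.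

Step 5. The stabilised, aromatic benzofuran-3-olate may attack the allyl unit from outside the coordination sphere of palladium and so erode facial discrimination, or the sense of induction may be opposite to that assumed. The fallback sets out from 8 and replaces asymmetric catalysis by resolution. The same decarboxylative allylation run with achiral Pd(PPh3)4 in THF should give the racemic ketone methyl (2RS)-2-allyl-2-methyl-3-oxo-2,3-dihydrobenzofuran-5-carboxylate F2. Preparative chromatography on a polysaccharide-based chiral stationary phase (supercritical CO2/MeOH) then separates 9 from its antipode methyl (2S)-2-allyl-2-methyl-3-oxo-2,3-dihydrobenzofuran-5-carboxylate F3, which is discarded, and the route is rejoined at 9.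

Step 7. Uncatalysed hydride transfer or weak discrimination between C2 and C4 may lower the facial selectivity, and slow reduction of the hindered ketone could allow the borane to add to the terminal alkene. The fallback sets out from 12 and relies on separation of diastereomers with recycling instead of catalyst control. Reduction with NaBH4 in MeOH at −20 °C, which cannot hydroborate, should give 13 together with its C3 epimer methyl (2R,3S)-2-allyl-3-hydroxy-2-methylchroman-6-carboxylate F4. The two diastereomers are separated on silica gel, the unwanted epimer is returned to 12 by Dess–Martin oxidation and reduced again, and the route is rejoined at 13.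

Further compounds
F1 | step 6 | methyl (2R)-2-allyl-2-methyl-3-methylidene-2,3-dihydrobenzofuran-5-carboxylate | COC(=O)c1ccc2c(c1)C(=C)[C@@](C)(CC=C)O2
F2 | step 5 | methyl (2RS)-2-allyl-2-methyl-3-oxo-2,3-dihydrobenzofuran-5-carboxylate (racemate) | COC(=O)c1ccc2c(c1)C(=O)C(C)(CC=C)O2
F3 | step 5 | methyl (2S)-2-allyl-2-methyl-3-oxo-2,3-dihydrobenzofuran-5-carboxylate | COC(=O)c1ccc2c(c1)C(=O)[C@](C)(CC=C)O2
F4 | step 7 | methyl (2R,3S)-2-allyl-3-hydroxy-2-methylchroman-6-carboxylate | COC(=O)c1ccc2c(c1)C[C@H](O)[C@@](C)(CC=C)O2
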